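If one reagent is charged short of the other, write its balance before reading any rate.

- delta: substrate 0.020 M; coupling partner 0.018 M; free catalyst 10 µM; the very flask that is asked about, followed so far
- flask: substrate 0.020 M; coupling partner 0.0180 M; free catalyst 10 µM

delta run (percent of the substrate charged)

| time / min | target / % | substrate / % |
|---|---|---|
| 2.00 | 2.1 | 96.1 |
| 4.00 | 4.9 | 96.1 |
| 6.00 | 6.7 | 93.7 |
| 8.00 | 7.8 | 91.9 |
| 10.0 | 10.6 | 90.3 |

(readings scatter by 1 percentage point)

- no earlier run changes the charge of free catalyst; that part of a forecast is a guess
- no earlier run changes the charge of coupling partner; that part of a forecast is a guess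

- apparent order in coupling partner when 30% of the substrate are converted (percent change of the rate of making target for one percent more coupling partner charged)
- apparent order in free catalyst when 30% of the substrate are converted (percent change of the rate of making target for one percent more free catalyst charged)

The delta run and the flask carry the same charges, so read the delta run as the flask's own start; their ratios of coupling partner to substrate are equal, so reckon one ceiling for both. No reading follows coupling partner, so assume one coupling partner spent per target. Coupling partner is then the limiting reagent, and its ceiling, the charge of coupling partner over the charge of substrate, is 90.0% of the substrate as target. Coupling partner left, as a fraction of its own charge, is one minus target over ceiling.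

| Target | Substrate left, reckoned | Coupling partner left, reckoned |
|---|---|---|
| 10.6% | 89.4% | 88.2% |
| 30% | 70.0% | 66.7% |
| 90.0% | 10.0% | 0% |

So at the asked point I reckon the flask's coupling partner to have lost 33.3% of its charge, more than the 30% lost by substrate. The readings vary neither charge, so I take no order from them.

The forecast gives 0.6 in coupling partner and 1 in free catalyst, holding that the first “could lie anywhere from saturated”.

    catalyst intermediate A ⇌ catalyst intermediate B (K = 0.980, k = 2400 min⁻¹)
    free catalyst ⇌ dormant form (K = 1.10, k = 0.0110 min⁻¹)
    coupling partner + free catalyst ⇌ catalyst intermediate A (K = 130 M⁻¹, k = 2000 M⁻¹ min⁻¹)
    substrate + catalyst intermediate B → catalyst intermediate C (k = 3.00 × 10⁵ M⁻¹ min⁻¹)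
    catalyst intermediate C → free catalyst + target (k = 61.0 min⁻¹)

The flask gives 1.3 in coupling partner and 1.2 in free catalyst. After 15.0 h it holds target at 90.0%, on the ceiling, with coupling partner at 0.0194% of its charge. At 1.50 h, target at 57.0% reckons to 36.7% coupling partner left, and the flask holds 36.6%. At that time, the step joining coupling partner and free catalyst to catalyst intermediate A relaxes, both ways together and by this step alone, with a half-life of 0.0243 min, far shorter than the 1.12 h of the flask's slowest mode.

(All runs were computed for substances that don't exist, noise included.)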